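**Strategy.** Ring C is disconnected at C11–C12, C13–C14 and C8–C14: a ring-B vinylketene plus an oxygenated alkyne. One photochemical operation (Wolff rearrangement, [2+2] addition, 4π opening, 6π closure) converts a C9 diazoacetyl cyclohexene and an isopropyl siloxyalkyne into the complete aromatic ring C. The step exploits the O/iPr/O pattern at C12–C14, with C11 unsubstituted and para to C14, fused at the C8=C9 bond of ring B. The precursor is a carvone-derived cyclohexene carrying the C5 isopropenyl group, the C10 methyl and propanoate, a C7 silyl ether and the C9 diazoketone. Phenol-to-quinone oxidation, desilylation and C7 oxidation finish the synthesis.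

Key step: step 12

Remark: abietane numbering is used for the seco skeleton (C10 quaternary, C5 the isopropenyl-bearing CH, C7 the ring-B carbinol/carbonyl carbon, C11–C14 ring C, C1–C3 the propanoate arm); the Criegee rearrangement is taken to proceed with retention at the migrating carbon, so (R)-carvone leads to the (R)-silyloxy enone 5.

Step 1
Reactants: 1 (R)-carvone
Product: 3 (5R)-5-acetoxy-2-methylcyclohex-2-en-1-one, via methoxy hydroperoxide 2 (not isolated)
Conditions: O3, CH2Cl2/MeOH, −78 °C; then Ac2O, Et3N, 4-dimethylaminopyridine (cat.), −78 °C → rt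
Reagents that add atoms: ozone, O=[O+][O-]; methanol, CO
Why: Ozone should cleave the electron-rich isopropenyl alkene in preference to the enone alkene, methanol traps the carbonyl oxide as a hydroperoxy ketal, and acetylation triggers a Criegee rearrangement in which the ring carbon migrates to oxygen with retention, so the stereocentre keeps its (R) sense and the acetyl group is the former C(CH3) unit of the isopropenyl group.

Step 2
Reactants: 3 (5R)-5-acetoxy-2-methylcyclohex-2-en-1-one
Product: 4 (5R)-5-hydroxy-2-methylcyclohex-2-en-1-one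
Conditions: K2CO3, MeOH, 0 °C
Reagents that add atoms: none
Why: Carbonate-mediated transesterification should free the secondary alcohol without touching the stereocentre, the low temperature suppressing β-elimination towards the cresol.

Step 3
Reactants: 4 (5R)-5-hydroxy-2-methylcyclohex-2-en-1-one
Product: 5 (5R)-5-(tert-butyldimethylsilyloxy)-2-methylcyclohex-2-en-1-one
Conditions: TBSCl, imidazole, DMF, 0 °C → rt
Reagents that add atoms: tert-butyldimethylsilyl chloride, CC(C)(C)[Si](C)(C)Cl
Why: Imidazole-promoted silylation of a secondary alcohol installs the group that directs the conjugate addition and is carried on as the C7 oxygen.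

Step 4
Reactants: 5 (5R)-5-(tert-butyldimethylsilyloxy)-2-methylcyclohex-2-en-1-one; 6 isopropenylmagnesium bromide; 7 allyl bromide
Product: 9 (2S,3S,5R)-2-allyl-5-(tert-butyldimethylsilyloxy)-2-methyl-3-(prop-1-en-2-yl)cyclohexan-1-one, via magnesium enolate 8 (not isolated)
Conditions: 6 (1.5 equiv), CuBr·SMe2 (0.2 equiv), THF, −78 → −40 °C; then 7 (3 equiv), HMPA, −78 → 0 °C
Reagents that add atoms: none
Why: Copper-catalysed conjugate addition should occur anti to the silyloxy group (axial attack on the half-chair, setting C5), and C-allylation of the regiodefined tetrasubstituted enolate should occur anti to the adjacent isopropenyl group, setting quaternary C10 with methyl cis and allyl trans to isopropenyl (tandem conjugate addition–enolate alkylation).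

Step 5
Reactants: 9 (2S,3S,5R)-2-allyl-5-(tert-butyldimethylsilyloxy)-2-methyl-3-(prop-1-en-2-yl)cyclohexan-1-one
Product: 11 (3R,5S,6S)-6-allyl-3-(tert-butyldimethylsilyloxy)-6-methyl-5-(prop-1-en-2-yl)cyclohex-1-en-1-yl trifluoromethanesulfonate, via potassium enolate 10 (not isolated)
Conditions: KN(SiMe3)2, THF, −78 °C; then N-(5-chloro-2-pyridyl)triflimide, −78 °C
Reagents that add atoms: N-(5-chloropyridin-2-yl)bis(trifluoromethanesulfonimide), O=S(=O)(N(c1ccc(Cl)cn1)S(=O)(=O)C(F)(F)F)C(F)(F)F
Why: The ketone can enolise only towards C8, so kinetic deprotonation and O-sulfonylation should give a single enol triflate (enol triflate formation), the low temperature keeping the β-silyloxy enolate from eliminating and the absence of the ester at this stage excluding Claisen-type side reactions.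

Step 6
Reactants: 11 (3R,5S,6S)-6-allyl-3-(tert-butyldimethylsilyloxy)-6-methyl-5-(prop-1-en-2-yl)cyclohex-1-en-1-yl trifluoromethanesulfonate
Product: 13 (3R,5S,6S)-3-(tert-butyldimethylsilyloxy)-6-(3-hydroxypropyl)-6-methyl-5-(prop-1-en-2-yl)cyclohex-1-en-1-yl trifluoromethanesulfonate, via alkylborane 12 (not isolated)
Conditions: Sia2BH, THF, 0 °C; then 30% H2O2, aq. NaOAc, 0 °C → rt
Reagents that add atoms: hydrogen peroxide, OO; disiamylborane, CC(C)C(C)BC(C)C(C)C (atoms retained only in 12)
Why: Disiamylborane should hydroborate the monosubstituted allyl alkene much faster than the hindered 1,1-disubstituted isopropenyl group or the electron-poor enol triflate, and buffered peroxide oxidation gives the anti-Markovnikov primary alcohol (hydroboration–oxidation).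

Step 7
Reactants: 13 (3R,5S,6S)-3-(tert-butyldimethylsilyloxy)-6-(3-hydroxypropyl)-6-methyl-5-(prop-1-en-2-yl)cyclohex-1-en-1-yl trifluoromethanesulfonate
Product: 15 3-[(1S,4R,6S)-4-(tert-butyldimethylsilyloxy)-1-methyl-6-(prop-1-en-2-yl)-2-(trifluoromethylsulfonyloxy)cyclohex-2-en-1-yl]propanoic acid, via aldehyde 14 (not isolated)
Conditions: TEMPO (2,2,6,6-tetramethylpiperidin-1-oxyl, cat.), PhI(OAc)2, MeCN/H2O, rt
Reagents that add atoms: water, O
Why: Nitroxyl-catalysed oxidation with PhI(OAc)2 in aqueous acetonitrile should take the primary alcohol through the aldehyde hydrate to the acid while leaving alkenes, silyl ether and enol triflate untouched.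

Step 8
Reactants: 15 3-[(1S,4R,6S)-4-(tert-butyldimethylsilyloxy)-1-methyl-6-(prop-1-en-2-yl)-2-(trifluoromethylsulfonyloxy)cyclohex-2-en-1-yl]propanoic acid
Product: 16 methyl 3-[(1S,4R,6S)-4-(tert-butyldimethylsilyloxy)-1-methyl-6-(prop-1-en-2-yl)-2-(trifluoromethylsulfonyloxy)cyclohex-2-en-1-yl]propanoate
Conditions: TMSCHN2, PhMe/MeOH, 0 °C → rt
Reagents that add atoms: trimethylsilyldiazomethane, C[Si](C)(C)C=[N+]=[N-]
Why: O-Methylation of the acid by diazomethane released from TMSCHN2 and methanol is a neutral esterification that puts no base- or acid-sensitive group at risk.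

Step 9
Reactants: 16 methyl 3-[(1S,4R,6S)-4-(tert-butyldimethylsilyloxy)-1-methyl-6-(prop-1-en-2-yl)-2-(trifluoromethylsulfonyloxy)cyclohex-2-en-1-yl]propanoate; 17 tributyl(1-ethoxyvinyl)stannane
Product: 19 methyl 3-[(1S,4R,6S)-2-acetyl-4-(tert-butyldimethylsilyloxy)-1-methyl-6-(prop-1-en-2-yl)cyclohex-2-en-1-yl]propanoate, via ethoxydiene 18 (not isolated)
Conditions: 17, Pd(PPh3)4 (cat.), LiCl, CuI (cat.), 1,4-dioxane, 90 °C; then 1 M aq. HCl, THF, 0 °C
Reagents that add atoms: water, O
Why: Stille coupling of the enol triflate with the α-ethoxyvinylstannane (LiCl and CuI assisting transmetallation at the hindered position next to C10) should give a 2-ethoxydiene whose enol ether is hydrolysed by cold dilute acid faster than the silyl ether, unveiling the C9 acetyl group.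

Step 10
Reactants: 19 methyl 3-[(1S,4R,6S)-2-acetyl-4-(tert-butyldimethylsilyloxy)-1-methyl-6-(prop-1-en-2-yl)cyclohex-2-en-1-yl]propanoate
Product: 21 methyl 3-[(1S,4R,6S)-4-(tert-butyldimethylsilyloxy)-2-(2-diazoacetyl)-1-methyl-6-(prop-1-en-2-yl)cyclohex-2-en-1-yl]propanoate, via trifluoroacetyl diketone 20 (not isolated)
Conditions: LiN(SiMe3)2, THF, −78 °C; CF3CO2CH2CF3; then MsN3, Et3N, H2O, MeCN, rt
Reagents that add atoms: methanesulfonyl azide, CS(=O)(=O)N=[N+]=[N-]; 2,2,2-trifluoroethyl trifluoroacetate, O=C(OCC(F)(F)F)C(F)(F)F (atoms retained only in 20)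
Why: Kinetic deprotonation of the methyl ketone (more acidic than the ester, α' faster than γ) and trifluoroacetylation should give an activated 1,3-diketone that undergoes diazo transfer with loss of the trifluoroacetyl group (detrifluoroacetylative diazo transfer), which avoids exposing the enone to diazomethane.

Step 11
Reactants: 22 ethyl isobutyrate; 23 dibromomethane
Product: 26 3-methyl-1-(triisopropylsilyloxy)but-1-yne, via dibromo enolate 24 (not isolated), via lithium ynolate 25 (not isolated)
Conditions: 23, lithium 2,2,6,6-tetramethylpiperidide, THF, −78 °C; LiN(SiMe3)2, −78 → −20 °C; n-BuLi, −78 °C → rt; then TIPSCl, −78 → 0 °C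
Reagents that add atoms: triisopropylsilyl chloride, CC(C)[Si](Cl)(C(C)C)C(C)C
Why: In this Kowalski ester homologation dibromomethyllithium adds to the ester, the derived dibromo enolate undergoes bromine–lithium exchange and 1,2-shift of the isopropyl group to the ynolate, and the bulky silyl chloride should react at oxygen to give the siloxyalkyne.

Step 12
Reactants: 21 methyl 3-[(1S,4R,6S)-4-(tert-butyldimethylsilyloxy)-2-(2-diazoacetyl)-1-methyl-6-(prop-1-en-2-yl)cyclohex-2-en-1-yl]propanoate; 26 3-methyl-1-(triisopropylsilyloxy)but-1-yne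
Product: 31 methyl (5S,7R,10S)-7-(tert-butyldimethylsilyloxy)-14-hydroxy-12-(triisopropylsilyloxy)-3,4-secoabieta-4(18),8,11,13-tetraen-3-oate, via vinylketene 27 (not isolated), via 4-vinylcyclobutenone 28 (not isolated), via dienylketene 29 (not isolated), via cyclohexa-2,4-dienone 30 (not isolated)
Conditions: 21 (0.1 M), 26 (2.5 equiv), degassed ClCH2CH2Cl, hν (254 nm, low-pressure Hg lamps, quartz), rt; then 80 °C
Reagents that add atoms: none
Why: Irradiation expels N2 and the C9 alkenyl group shifts from the acyl carbon to the diazo carbon (photochemical Wolff rearrangement), so that the former diazo carbon becomes C11 on C9 and the former carbonyl carbon becomes the ketene carbon C14 of vinylketene 27. The ketene adds the siloxyalkyne in a [2+2] cycloaddition (C14–C13 and C11–C12), cyclobutenone 28 opens by 4π electrocyclic ring opening with cleavage of C11–C14 to the (Z)-dienylketene 29, and ring C closes by thermal 6π electrocyclisation of C14 onto C8, after which dienone 30 enolises to the phenol; warming completes these pericyclic steps. The closest known reaction type is the Danheiser benzannulation in its photochemical variant with α-diazo enones and siloxyalkynes. No stereocentre is created, because the transient sp3 centres at C11 and C8 are erased on aromatisation, and C5, C7 and C10 are untouched under the neutral conditions. The step needs regioselectivity in the [2+2] event, secured by the polarisation of the ynol ether (its isopropyl-bearing carbon is the nucleophile and bonds to the electrophilic ketene carbon), and chemoselectivity for the alkyne over the isopropenyl alkene, secured by the high ketenophilicity of the siloxyalkyne used in excess. Because the C8=C9 alkene of ring B serves as the vinyl unit, C11 is left unsubstituted and para to the new C14 phenol.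

Step 13
Reactants: 31 methyl (5S,7R,10S)-7-(tert-butyldimethylsilyloxy)-14-hydroxy-12-(triisopropylsilyloxy)-3,4-secoabieta-4(18),8,11,13-tetraen-3-oate
Product: 32 methyl (5S,7R,10S)-7-(tert-butyldimethylsilyloxy)-11,14-dioxo-12-(triisopropylsilyloxy)-3,4-secoabieta-4(18),8,12-trien-3-oate
Conditions: (KSO3)2NO, KH2PO4, methyltrioctylammonium chloride (cat.), CH2Cl2/H2O, rt
Reagents that add atoms: potassium nitrosodisulfonate, [K+].[K+].[O]N(S(=O)(=O)[O-])S(=O)(=O)[O-]
Why: In this Teuber-type phenol oxidation the nitrosodisulfonate radical abstracts the C14 hydroxyl hydrogen and a second radical is captured at C11, the only unsubstituted ring position, which should give the 11,14-p-quinone while silyl ethers, ester and alkene stay intact.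

Step 14
Reactants: 32 methyl (5S,7R,10S)-7-(tert-butyldimethylsilyloxy)-11,14-dioxo-12-(triisopropylsilyloxy)-3,4-secoabieta-4(18),8,12-trien-3-oate
Product: 33 methyl (5S,7R,10S)-7,12-dihydroxy-11,14-dioxo-3,4-secoabieta-4(18),8,12-trien-3-oate
Conditions: HF·pyridine, THF, 0 °C → rt
Reagents that add atoms: none
Why: Fluoride-driven desilylation should cleave the very labile silyl vinylogous ester at O12 and then the secondary C7 silyl ether under mildly acidic conditions that the quinone, ester and isopropenyl group tolerate.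

Step 15
Reactants: 33 methyl (5S,7R,10S)-7,12-dihydroxy-11,14-dioxo-3,4-secoabieta-4(18),8,12-trien-3-oate
Product: 34 methyl (5S,10S)-12-hydroxy-7,11,14-trioxo-3,4-secoabieta-4(18),8,12-trien-3-oate (CNP0308749.1)
Conditions: Dess–Martin periodinane, CH2Cl2, rt
Reagents that add atoms: none
Why: Dess–Martin oxidation of the secondary alcohol allylic to the quinone should give the C7 ketone under neutral conditions, the 12-hydroxyl not being oxidisable and neither C5 (β to the new ketone) nor quaternary C10 being epimerisable.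

**Compound list**

1 | (R)-carvone, (5R)-2-methyl-5-(prop-1-en-2-yl)cyclohex-2-en-1-one | CC1=CC[C@H](CC1=O)C(C)=C | starting material
2 | (5R)-5-(1-hydroperoxy-1-methoxyethyl)-2-methylcyclohex-2-en-1-one (in situ, both ketal epimers) | CC1=CC[C@H](CC1=O)C(C)(OC)OO | intermediate
3 | (5R)-5-acetoxy-2-methylcyclohex-2-en-1-one | CC1=CC[C@H](CC1=O)OC(C)=O | intermediate
4 | (5R)-5-hydroxy-2-methylcyclohex-2-en-1-one | CC1=CC[C@H](CC1=O)O | intermediate
5 | (5R)-5-(tert-butyldimethylsilyloxy)-2-methylcyclohex-2-en-1-one | CC1=CC[C@H](CC1=O)O[Si](C)(C)C(C)(C)C | intermediate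
6 | isopropenylmagnesium bromide | CC(=C)[Mg]Br | starting material
7 | allyl bromide | C=CCBr | starting material
8 | bromomagnesium (3S,5R)-5-(tert-butyldimethylsilyloxy)-2-methyl-3-(prop-1-en-2-yl)cyclohex-1-en-1-olate (in situ) | CC1=C(O[Mg]Br)C[C@H](O[Si](C)(C)C(C)(C)C)C[C@H]1C(C)=C | intermediate
9 | (2S,3S,5R)-2-allyl-5-(tert-butyldimethylsilyloxy)-2-methyl-3-(prop-1-en-2-yl)cyclohexan-1-one | O=C1C[C@H](O[Si](C)(C)C(C)(C)C)C[C@@H](C(C)=C)[C@]1(C)CC=C | intermediate
10 | potassium (3R,5S,6S)-6-allyl-3-(tert-butyldimethylsilyloxy)-6-methyl-5-(prop-1-en-2-yl)cyclohex-1-en-1-olate (in situ) | [K]OC1=C[C@H](O[Si](C)(C)C(C)(C)C)C[C@@H](C(C)=C)[C@]1(C)CC=C | intermediate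
11 | (3R,5S,6S)-6-allyl-3-(tert-butyldimethylsilyloxy)-6-methyl-5-(prop-1-en-2-yl)cyclohex-1-en-1-yl trifluoromethanesulfonate | O=S(=O)(OC1=C[C@H](O[Si](C)(C)C(C)(C)C)C[C@@H](C(C)=C)[C@]1(C)CC=C)C(F)(F)F | intermediate
12 | B-alkyl disiamylborane from 11, boron on the terminal carbon of the former allyl group (in situ) | O=S(=O)(OC1=C[C@H](O[Si](C)(C)C(C)(C)C)C[C@@H](C(C)=C)[C@]1(C)CCCB(C(C)C(C)C)C(C)C(C)C)C(F)(F)F | intermediate
13 | (3R,5S,6S)-3-(tert-butyldimethylsilyloxy)-6-(3-hydroxypropyl)-6-methyl-5-(prop-1-en-2-yl)cyclohex-1-en-1-yl trifluoromethanesulfonate | O=S(=O)(OC1=C[C@H](O[Si](C)(C)C(C)(C)C)C[C@@H](C(C)=C)[C@]1(C)CCCO)C(F)(F)F | intermediate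
14 | (3R,5S,6S)-3-(tert-butyldimethylsilyloxy)-6-methyl-6-(3-oxopropyl)-5-(prop-1-en-2-yl)cyclohex-1-en-1-yl trifluoromethanesulfonate (in situ) | O=S(=O)(OC1=C[C@H](O[Si](C)(C)C(C)(C)C)C[C@@H](C(C)=C)[C@]1(C)CCC=O)C(F)(F)F | intermediate
15 | 3-[(1S,4R,6S)-4-(tert-butyldimethylsilyloxy)-1-methyl-6-(prop-1-en-2-yl)-2-(trifluoromethylsulfonyloxy)cyclohex-2-en-1-yl]propanoic acid | O=S(=O)(OC1=C[C@H](O[Si](C)(C)C(C)(C)C)C[C@@H](C(C)=C)[C@]1(C)CCC(=O)O)C(F)(F)F | intermediate
16 | methyl 3-[(1S,4R,6S)-4-(tert-butyldimethylsilyloxy)-1-methyl-6-(prop-1-en-2-yl)-2-(trifluoromethylsulfonyloxy)cyclohex-2-en-1-yl]propanoate | O=S(=O)(OC1=C[C@H](O[Si](C)(C)C(C)(C)C)C[C@@H](C(C)=C)[C@]1(C)CCC(=O)OC)C(F)(F)F | intermediate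
17 | tributyl(1-ethoxyvinyl)stannane | CCOC(=C)[Sn](CCCC)(CCCC)CCCC | starting material
18 | methyl 3-[(1S,4R,6S)-4-(tert-butyldimethylsilyloxy)-2-(1-ethoxyvinyl)-1-methyl-6-(prop-1-en-2-yl)cyclohex-2-en-1-yl]propanoate (in situ) | CCOC(=C)C1=C[C@H](O[Si](C)(C)C(C)(C)C)C[C@@H](C(C)=C)[C@]1(C)CCC(=O)OC | intermediate
19 | methyl 3-[(1S,4R,6S)-2-acetyl-4-(tert-butyldimethylsilyloxy)-1-methyl-6-(prop-1-en-2-yl)cyclohex-2-en-1-yl]propanoate | CC(=O)C1=C[C@H](O[Si](C)(C)C(C)(C)C)C[C@@H](C(C)=C)[C@]1(C)CCC(=O)OC | intermediate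
20 | methyl 3-[(1S,4R,6S)-4-(tert-butyldimethylsilyloxy)-1-methyl-6-(prop-1-en-2-yl)-2-(4,4,4-trifluoro-3-oxobutanoyl)cyclohex-2-en-1-yl]propanoate (in situ) | O=C(CC(=O)C1=C[C@H](O[Si](C)(C)C(C)(C)C)C[C@@H](C(C)=C)[C@]1(C)CCC(=O)OC)C(F)(F)F | intermediate
21 | methyl 3-[(1S,4R,6S)-4-(tert-butyldimethylsilyloxy)-2-(2-diazoacetyl)-1-methyl-6-(prop-1-en-2-yl)cyclohex-2-en-1-yl]propanoate | [N-]=[N+]=CC(=O)C1=C[C@H](O[Si](C)(C)C(C)(C)C)C[C@@H](C(C)=C)[C@]1(C)CCC(=O)OC | intermediate
22 | ethyl isobutyrate (ethyl 2-methylpropanoate) | CCOC(=O)C(C)C | starting material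
23 | dibromomethane | BrCBr | starting material
24 | lithium 1,1-dibromo-3-methylbut-1-en-2-olate (in situ) | [Li]OC(C(C)C)=C(Br)Br | intermediate
25 | lithium 3-methylbut-1-yn-1-olate (in situ) | [Li]OC#CC(C)C | intermediate
26 | 3-methyl-1-(triisopropylsilyloxy)but-1-yne | CC(C)C#CO[Si](C(C)C)(C(C)C)C(C)C | intermediate
27 | vinylketene: methyl 3-[(1S,4R,6S)-4-(tert-butyldimethylsilyloxy)-1-methyl-2-(2-oxoethenyl)-6-(prop-1-en-2-yl)cyclohex-2-en-1-yl]propanoate (in situ) | O=C=CC1=C[C@H](O[Si](C)(C)C(C)(C)C)C[C@@H](C(C)=C)[C@]1(C)CCC(=O)OC | intermediate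
28 | 4-vinylcyclobutenone: the ring-B C9 carbon carries a 3-isopropyl-4-oxo-2-(triisopropylsilyloxy)cyclobut-2-en-1-yl group (in situ, both epimers at C11) | O=C1C(C(C)C)=C(O[Si](C(C)C)(C(C)C)C(C)C)C1C2=C[C@H](O[Si](C)(C)C(C)(C)C)C[C@@H](C(C)=C)[C@]2(C)CCC(=O)OC | intermediate
29 | (Z)-dienylketene: the ring-B C9 carbon carries a 3-isopropyl-4-oxo-2-(triisopropylsilyloxy)buta-1,3-dien-1-yl group (in situ) | O=C=C(C(C)C)/C(O[Si](C(C)C)(C(C)C)C(C)C)=C\C1=C[C@H](O[Si](C)(C)C(C)(C)C)C[C@@H](C(C)=C)[C@]1(C)CCC(=O)OC | intermediate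
30 | cyclohexa-2,4-dienone: 8H-14-keto tautomer of 31 (in situ) | O=C1C(C(C)C)=C(O[Si](C(C)C)(C(C)C)C(C)C)C=C2C1[C@H](O[Si](C)(C)C(C)(C)C)C[C@@H](C(C)=C)[C@]2(C)CCC(=O)OC | intermediate
31 | methyl (5S,7R,10S)-7-(tert-butyldimethylsilyloxy)-14-hydroxy-12-(triisopropylsilyloxy)-3,4-secoabieta-4(18),8,11,13-tetraen-3-oate | CC(C)c1c(O[Si](C(C)C)(C(C)C)C(C)C)cc2c(c1O)[C@H](O[Si](C)(C)C(C)(C)C)C[C@@H](C(C)=C)[C@]2(C)CCC(=O)OC | intermediate
32 | methyl (5S,7R,10S)-7-(tert-butyldimethylsilyloxy)-11,14-dioxo-12-(triisopropylsilyloxy)-3,4-secoabieta-4(18),8,12-trien-3-oate | CC(C)C1=C(O[Si](C(C)C)(C(C)C)C(C)C)C(=O)C2=C(C1=O)[C@H](O[Si](C)(C)C(C)(C)C)C[C@@H](C(C)=C)[C@]2(C)CCC(=O)OC | intermediate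
33 | methyl (5S,7R,10S)-7,12-dihydroxy-11,14-dioxo-3,4-secoabieta-4(18),8,12-trien-3-oate | CC(C)C1=C(O)C(=O)C2=C(C1=O)[C@H](O)C[C@@H](C(C)=C)[C@]2(C)CCC(=O)OC | intermediate
34 | methyl (5S,10S)-12-hydroxy-7,11,14-trioxo-3,4-secoabieta-4(18),8,12-trien-3-oate (CNP0308749.1) | C=C(C)[C@@H]1CC(=O)C2=C(C(=O)C(O)=C(C(C)C)C2=O)[C@@]1(C)CCC(=O)OC | target

**Step count and risk**

Total: 15 steps. Longest linear sequence: 14 steps (steps 1–10 and 12–15 from 1); step 11 is a one-step branch.

Steps most likely to fail: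

1. Step 12. The vinylketene may be diverted before it meets the alkyne (intramolecular capture by the isopropenyl alkene, dimerisation, acylation of the product phenol), or photolysis may stall as absorbing by-products build up. The fallback reaches the same 4-vinylcyclobutenone by cross-coupling instead of ketene chemistry; it sets out from 16 and 26 and comes back at 28, which is then heated on to 31 as in step 12. Triflate 16 is stannylated with Me3SnSnMe3, Pd(PPh3)4 and LiCl to the C9 trimethylstannane F1. Alkyne 26 takes up dichloroketene (Cl3CCOCl, Zn–Cu couple, Et2O/DME) with the same ynol-ether regiochemistry to give the 4,4-dichlorocyclobutenone F2, which one equivalent of Zn in AcOH/TMEDA/EtOH at 0 °C should reduce to the monochloride F3. Coupling of F1 with F3 (PdCl2(PhCN)2, tri(2-furyl)phosphine, dioxane, 50 → 100 °C) forms C9–C11 and delivers 28.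

2. Step 4. The risks are incomplete C-allylation of the magnesium enolate, proton transfer followed by β-elimination of the silyloxy group, and insufficient facial selectivity at C10. The fallback sets out from 5 and comes back at 9. The enolate 8 from the same conjugate addition is O-acylated with allyl chloroformate to the allyl enol carbonate F4, and Pd(PPh3)4 in THF at rt then effects decarboxylative allylation (Tsuji allylation) under neutral conditions. The quaternary centre forms regiospecifically at C10 and should again form anti to the isopropenyl group.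

3. Step 10. Competing enolisation at the ester or at the γ-position (C7–H), or incomplete acyl transfer, would erode the diazo transfer. The fallback sets out from 16 and comes back at 21. Palladium-catalysed hydroxycarbonylation (Pd(OAc)2, 1,1'-bis(diphenylphosphino)ferrocene, CO, KOAc, DMF) gives the C9 carboxylic acid F5. 1-Chloro-N,N,2-trimethylprop-1-en-1-amine converts it under neutral conditions into the acid chloride F6, and acylation of excess diazomethane (Et2O, 0 °C) gives 21. The trisubstituted C8=C9 alkene next to quaternary C10 should resist dipolar cycloaddition.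

**Further compounds**

F1 | step 12 | methyl 3-[(1S,4R,6S)-4-(tert-butyldimethylsilyloxy)-1-methyl-6-(prop-1-en-2-yl)-2-(trimethylstannyl)cyclohex-2-en-1-yl]propanoate | C[Sn](C)(C)C1=C[C@H](O[Si](C)(C)C(C)(C)C)C[C@@H](C(C)=C)[C@]1(C)CCC(=O)OC
F2 | step 12 | 4,4-dichloro-2-isopropyl-3-(triisopropylsilyloxy)cyclobut-2-en-1-one | O=C1C(C(C)C)=C(O[Si](C(C)C)(C(C)C)C(C)C)C1(Cl)Cl
F3 | step 12 | 4-chloro-2-isopropyl-3-(triisopropylsilyloxy)cyclobut-2-en-1-one (racemic) | O=C1C(C(C)C)=C(O[Si](C(C)C)(C(C)C)C(C)C)C1Cl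
F4 | step 4 | allyl (3S,5R)-5-(tert-butyldimethylsilyloxy)-2-methyl-3-(prop-1-en-2-yl)cyclohex-1-en-1-yl carbonate | CC1=C(OC(=O)OCC=C)C[C@H](O[Si](C)(C)C(C)(C)C)C[C@H]1C(C)=C
F5 | step 10 | (3R,5S,6S)-3-(tert-butyldimethylsilyloxy)-6-(3-methoxy-3-oxopropyl)-6-methyl-5-(prop-1-en-2-yl)cyclohex-1-ene-1-carboxylic acid | OC(=O)C1=C[C@H](O[Si](C)(C)C(C)(C)C)C[C@@H](C(C)=C)[C@]1(C)CCC(=O)OC
F6 | step 10 | (3R,5S,6S)-3-(tert-butyldimethylsilyloxy)-6-(3-methoxy-3-oxopropyl)-6-methyl-5-(prop-1-en-2-yl)cyclohex-1-ene-1-carbonyl chloride | ClC(=O)C1=C[C@H](O[Si](C)(C)C(C)(C)C)C[C@@H](C(C)=C)[C@]1(C)CCC(=O)OC
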